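The bicyclic core is read as a toluene ring plus one carbon: ring atoms C5–C10 (methyl on C8, oxygen on C6) are the arene, and the methyl-bearing C1 is inserted between C5 and C10 while it also closes the five-membered ring C1–C2–C3–C4–C5. A metal carbene at C1, tethered through C2–C3–C4 to the ipso carbon C5, does this in one operation (C1–C5 and C1–C10 formed, cyclopentane closed, benzene expanded to the cycloheptatriene, quaternary C1 set). The precursor is an α-methyl α-diazoketone whose C4 carbinol oxygen and ortho phenol oxygen are tied in one di-tert-butylsilylene, which fixes the face of attack and later unmasks the C6 ketone and C4 hydroxyl together.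

Key step: step 7

Locants used for every compound: C1 quaternary ring-fusion carbon (CH3); C2, C3 CH2; C4 carbinol carbon (isopropyl); C5 ring-fusion CH; C6 CH–O; C7 CH2; C8 methyl-bearing alkene carbon; C9 alkene CH; C10 CH2 on C1. Azulene locants in names: 1 = C2, 2 = C3, 3 = C4, 3a = C5, 4 = C6, 5 = C7, 6 = C8, 7 = C9, 8 = C10, 8a = C1.

Assumption: the (S,S)-configured allylchlorosilane of step 2 is taken to add allyl to the Si face of the aryl ketone; if the sense proves opposite, its (R,R)-enantiomer is used and nothing else changes.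

Step 1
Reactants: 1 m-cresol; 2 isobutyryl chloride
Product: 4 1-(2-hydroxy-4-methylphenyl)-2-methylpropan-1-one, via m-tolyl isobutyrate 3 (not isolated)
Conditions: 2 (1.05 equiv), neat, 80 °C; then AlCl3 (1.3 equiv), 150 °C; ice/2 M HCl
Reagents that add atoms: none
Why: O-acylation followed by a thermal Fries rearrangement, in which AlCl3 at this temperature should move the acyl group to the open ortho position para to the methyl group, where the product is held as its aluminium chelate.

Step 2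
Reactants: 4 1-(2-hydroxy-4-methylphenyl)-2-methylpropan-1-one; 5 (3aS,7aS)-2-allyl-1,3-bis(4-bromobenzyl)-2-chlorooctahydro-1H-1,3,2-benzodiazasilole
Product: 6 2-[(3R)-3-hydroxy-2-methylhex-5-en-3-yl]-5-methylphenol
Conditions: 5 (1.5 equiv), CH2Cl2, 25→40 °C; then 1 M aq. NaOH, 0 °C; aq. NH4Cl
Reagents that add atoms: none
Why: Phenol-directed asymmetric allylation of a 2-hydroxyaryl ketone with a strained chiral allylchlorosilane, in which the phenol binds silicon, the hindered carbonyl is activated intramolecularly and allyl is transferred through a closed chair transition state whose diamine backbone selects the Si face, setting C4 as R.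

Step 3
Reactants: 6 2-[(3R)-3-hydroxy-2-methylhex-5-en-3-yl]-5-methylphenol
Product: 7 (4R)-4-allyl-2,2-di-tert-butyl-4-isopropyl-7-methyl-4H-benzo[d][1,3,2]dioxasiline
Conditions: t-Bu2Si(OTf)2 (1.2 equiv), 2,6-lutidine (3 equiv), DMF, 0→40 °C
Reagents that add atoms: di-tert-butylsilyl bis(trifluoromethanesulfonate), CC(C)(C)[Si](OS(=O)(=O)C(F)(F)F)(OS(=O)(=O)C(F)(F)F)C(C)(C)C
Why: Silylene protection of a 1,3-related phenol/tertiary alcohol pair, in which the phenol is silylated first and the hindered carbinol then closes the six-membered ring intramolecularly under buffered conditions that should not ionise the benzylic C–O bond.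

Step 4
Reactants: 7 (4R)-4-allyl-2,2-di-tert-butyl-4-isopropyl-7-methyl-4H-benzo[d][1,3,2]dioxasiline
Product: 8 2-[(4R)-2,2-di-tert-butyl-4-isopropyl-7-methyl-4H-benzo[d][1,3,2]dioxasilin-4-yl]acetaldehyde
Conditions: O3, CH2Cl2, −78 °C (Sudan Red 7B end point); PPh3, −78 °C→rt
Reagents that add atoms: ozone, [O-][O+]=O
Why: Ozonolysis with reductive work-up, in which the terminal alkene reacts far faster than the silyloxy arene and the indicator dye marks the point at which the gas flow is stopped.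

Step 5
Reactants: 8 2-[(4R)-2,2-di-tert-butyl-4-isopropyl-7-methyl-4H-benzo[d][1,3,2]dioxasilin-4-yl]acetaldehyde
Product: 9 2-[(4R)-2,2-di-tert-butyl-4-isopropyl-7-methyl-4H-benzo[d][1,3,2]dioxasilin-4-yl]acetic acid
Conditions: NaClO2, NaH2PO4, 2-methylbut-2-ene, t-BuOH/H2O, 0 °C→rt
Reagents that add atoms: sodium chlorite, [Na+].[O-]Cl=O
Why: Pinnick oxidation, in which chlorous acid converts the aldehyde to the acid while the alkene scavenger removes hypochlorous acid before it can chlorinate the electron-rich ring, and the buffered medium should leave the silylene intact.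

Step 6
Reactants: 9 2-[(4R)-2,2-di-tert-butyl-4-isopropyl-7-methyl-4H-benzo[d][1,3,2]dioxasilin-4-yl]acetic acid; 10 N-ethyl-N-nitrosourea
Product: 13 3-diazo-1-[(4R)-2,2-di-tert-butyl-4-isopropyl-7-methyl-4H-benzo[d][1,3,2]dioxasilin-4-yl]butan-2-one, via acid chloride 11 (not isolated), via diazoethane 12 (not isolated)
Conditions: 9, 1-chloro-N,N,2-trimethylprop-1-en-1-amine (1.2 equiv), CH2Cl2, 0 °C→rt; added to CH3CHN2 (3 equiv, from 10, 40% aq. KOH, Et2O, 0 °C), Et2O, −20→0 °C
Reagents that add atoms: none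
Why: Acylation of a diazoalkane (the diazoketone synthesis of the Arndt–Eistert sequence), in which the acid chloride is made under neutral conditions with the α-chloroenamine and adds to excess diazoethane, the surplus taking up HCl so that no α-chloroketone forms.

Step 7
Reactants: 13 3-diazo-1-[(4R)-2,2-di-tert-butyl-4-isopropyl-7-methyl-4H-benzo[d][1,3,2]dioxasilin-4-yl]butan-2-one (the 2-diazo-6-methyl-5-oxy-5-(2-oxy-4-methylphenyl)heptan-3-one skeleton, both oxygens in one silylene)
Product: 15 (3R,8aR)-3,4-[(di-tert-butylsilanediyl)bis(oxy)]-3-isopropyl-6,8a-dimethyl-3,8a-dihydroazulen-1(2H)-one, via norcaradiene 14 (not isolated)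
Conditions: Rh2(OAc)4 (1 mol %), CH2Cl2 (0.01 M), 40 °C, slow addition of 13
Reagents that add atoms: none
Why: Rh2(OAc)4 (divalent rhodium) expels N2 from 13 to give an electrophilic α-keto carbenoid at C1 that cyclopropanates the arene bond C5–C10, and the norcaradiene 14 opens by a thermal 6π disrotatory electrocyclic reaction to the cycloheptatriene 15; this is the intramolecular Buchner reaction of 1-diazo-4-arylbutan-2-ones, which is established for α-methyl α-diazoketones. The five-membered ring is closed by the C1–C5 bond of the [2+1] addition, the three-atom tether C2–C3–C4 allowing only a fused ipso/ortho cyclopropane, and the seven-membered ring arises from the benzene ring by cleavage of C5–C10 with C1 left between the two atoms. The new quaternary centre C1 is controlled by C4: the silylene holds O4 in the arene plane beside O6, so C3 and the isopropyl group lie on opposite faces, the carbenoid can reach only the face that carries C3, and the C1 methyl should end up cis to O4 and trans to isopropyl (8aR). Regioselectivity for C10 over the oxygen-bearing C6 follows from the same lock, which tilts C3 toward C10, and from the substituent on C6. Chemoselectivity over 1,2-hydride migration from the C1 methyl and over insertion into the isopropyl C–H rests on the electron-rich arene, the electrophilic carboxylate catalyst and slow addition at high dilution.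

Step 8
Reactants: 15 (3R,8aR)-3,4-[(di-tert-butylsilanediyl)bis(oxy)]-3-isopropyl-6,8a-dimethyl-3,8a-dihydroazulen-1(2H)-one
Product: 16 (3R,8aR)-3,4-[(di-tert-butylsilanediyl)bis(oxy)]-3-isopropyl-6,8a-dimethyl-1,2,3,8a-tetrahydroazulen-1-ol
Conditions: NaBH4, MeOH/THF, −20→0 °C
Reagents that add atoms: none
Why: Borohydride 1,2-reduction of the only carbonyl group, which gives a C2 carbinol (either epimer, removed later) and ends the cyclopropyl ketone character that could let the norcaradiene form rearrange to a tetralone.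

Step 9
Reactants: 16 (3R,8aR)-3,4-[(di-tert-butylsilanediyl)bis(oxy)]-3-isopropyl-6,8a-dimethyl-1,2,3,8a-tetrahydroazulen-1-ol
Product: 18 (3R,3aR,8aR)-1,3-dihydroxy-3-isopropyl-6,8a-dimethyl-1,2,3,3a-tetrahydroazulen-4(8aH)-one, via trienol 17 (not isolated)
Conditions: HF·pyridine, pyridine, THF, 0 °C
Reagents that add atoms: none
Why: Fluoride cleavage of the silylene (a silyl enol ether at O6, a silyl ether at O4) gives trienol 17, which ketonises by protonation at C5; C5 is epimerisable next to the carbonyl and should settle in the trans ring fusion (H5 anti to the C1 methyl), in which C6 avoids the isopropyl group and the C4 hydroxyl hydrogen-bonds to the ketone.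

Step 10
Reactants: 18 (3R,3aR,8aR)-1,3-dihydroxy-3-isopropyl-6,8a-dimethyl-1,2,3,3a-tetrahydroazulen-4(8aH)-one
Product: 19 (3R,3aR,8aR)-1,3-dihydroxy-3-isopropyl-6,8a-dimethyl-1,2,3,3a,8,8a-hexahydroazulen-4(5H)-one
Conditions: (η6-naphthalene)Cr(CO)3 (20 mol %), H2 (70 atm), THF, 45 °C
Reagents that add atoms: none
Why: Cr(CO)3-catalysed 1,4-hydrogenation of a conjugated s-cis diene, in which the zerovalent chromium fragment binds C7=C8–C9=C10 (held cisoid by the ring) and delivers H2 to C7 and C10 only, so the C8=C9 alkene and the now unconjugated ketone should remain under neutral conditions.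

Step 11
Reactants: 19 (3R,3aR,8aR)-1,3-dihydroxy-3-isopropyl-6,8a-dimethyl-1,2,3,3a,8,8a-hexahydroazulen-4(5H)-one
Product: 20 O-[(3R,3aR,8aR)-3-hydroxy-3-isopropyl-6,8a-dimethyl-4-oxo-1,2,3,3a,4,5,8,8a-octahydroazulen-1-yl] O-phenyl carbonothioate
Conditions: PhOC(S)Cl (1.5 equiv), pyridine, DMAP (cat.), CH2Cl2, 0 °C→rt
Reagents that add atoms: O-phenyl chlorothionoformate, S=C(Cl)Oc1ccccc1
Why: Thioacylation of the secondary C2 alcohol as the first half of a Barton–McCombie deoxygenation, the tertiary C4 hydroxyl being inert under these mild conditions; the step is placed after the diene reduction because a C2 radical beside a vinyl-substituted C1 would undergo 1,2-vinyl shift.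

Step 12
Reactants: 20 O-[(3R,3aR,8aR)-3-hydroxy-3-isopropyl-6,8a-dimethyl-4-oxo-1,2,3,3a,4,5,8,8a-octahydroazulen-1-yl] O-phenyl carbonothioate
Product: 21 (3R,3aR,8aR)-3-hydroxy-3-isopropyl-6,8a-dimethyl-1,2,3,3a,8,8a-hexahydroazulen-4(5H)-one
Conditions: Bu3SnH (1.5 equiv), AIBN (0.2 equiv), toluene, 90 °C
Reagents that add atoms: none
Why: Barton–McCombie deoxygenation, in which the stannyl radical adds to sulfur, the C2–O bond fragments and the secondary C2 radical, which no longer has an adjacent alkene, abstracts hydrogen from the stannane.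

Step 13
Reactants: 21 (3R,3aR,8aR)-3-hydroxy-3-isopropyl-6,8a-dimethyl-1,2,3,3a,8,8a-hexahydroazulen-4(5H)-one
Product: 22 (3R,3aS,4S,8aR)-3-isopropyl-6,8a-dimethyl-1,2,3,3a,4,5,8,8a-octahydroazulene-3,4-diol
Conditions: Me4NBH(OAc)3 (5 equiv), MeCN/AcOH (1:1), −30→−20 °C
Reagents that add atoms: none
Why: Evans–Saksena hydroxyl-directed reduction, in which the C4 hydroxyl exchanges onto boron and hydride is delivered intramolecularly to the face of C6 on which O4 lies, so H6 should enter cis to O4 and the new hydroxyl trans to it and cis to H5 (6S).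

Step 14
Reactants: 22 (3R,3aS,4S,8aR)-3-isopropyl-6,8a-dimethyl-1,2,3,3a,4,5,8,8a-octahydroazulene-3,4-diol; 23 (E)-4-acetoxycinnamic acid
Product: 24 (3R,3aS,4S,8aR)-3-hydroxy-3-isopropyl-6,8a-dimethyl-1,2,3,3a,4,5,8,8a-octahydroazulen-4-yl (E)-3-(4-acetoxyphenyl)acrylate
Conditions: 23 (1.5 equiv), DCC (1.6 equiv), DMAP (0.3 equiv), CH2Cl2, 0 °C→rt
Reagents that add atoms: none
Why: Steglich esterification, in which the DMAP-activated acyl group acylates the secondary C6 hydroxyl while the tertiary C4 hydroxyl cannot react, the E geometry of the acid being carried through unchanged.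

Step 15
Reactants: 24 (3R,3aS,4S,8aR)-3-hydroxy-3-isopropyl-6,8a-dimethyl-1,2,3,3a,4,5,8,8a-octahydroazulen-4-yl (E)-3-(4-acetoxyphenyl)acrylate
Product: 25 (3R,3aS,4S,8aR)-3-hydroxy-3-isopropyl-6,8a-dimethyl-1,2,3,3a,4,5,8,8a-octahydroazulen-4-yl (E)-3-(4-hydroxyphenyl)acrylate
Conditions: pyrrolidine (3 equiv), CH2Cl2, 0 °C
Reagents that add atoms: none
Why: Chemoselective aminolysis of an aryl acetate, which is far more electrophilic than the hindered secondary cinnamate, so pyrrolidine should free the phenol without cleaving the ester or adding to the conjugated alkene.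

Compound list
1 | m-cresol | Cc1cccc(O)c1 | starting material
2 | isobutyryl chloride | CC(C)C(Cl)=O | starting material
3 | m-tolyl isobutyrate | CC(C)C(=O)Oc1cccc(C)c1 | intermediate (not isolated)
4 | 1-(2-hydroxy-4-methylphenyl)-2-methylpropan-1-one | CC(C)C(=O)c1ccc(C)cc1O | intermediate
5 | (3aS,7aS)-2-allyl-1,3-bis(4-bromobenzyl)-2-chlorooctahydro-1H-1,3,2-benzodiazasilole | C=CC[Si]1(Cl)N(Cc2ccc(Br)cc2)[C@H]3CCCC[C@@H]3N1Cc4ccc(Br)cc4 | starting material
6 | 2-[(3R)-3-hydroxy-2-methylhex-5-en-3-yl]-5-methylphenol | C=CC[C@@](O)(C(C)C)c1ccc(C)cc1O | intermediate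
7 | (4R)-4-allyl-2,2-di-tert-butyl-4-isopropyl-7-methyl-4H-benzo[d][1,3,2]dioxasiline | C=CC[C@]1(C(C)C)O[Si](C(C)(C)C)(C(C)(C)C)Oc2cc(C)ccc12 | intermediate
8 | 2-[(4R)-2,2-di-tert-butyl-4-isopropyl-7-methyl-4H-benzo[d][1,3,2]dioxasilin-4-yl]acetaldehyde | O=CC[C@]1(C(C)C)O[Si](C(C)(C)C)(C(C)(C)C)Oc2cc(C)ccc12 | intermediate
9 | 2-[(4R)-2,2-di-tert-butyl-4-isopropyl-7-methyl-4H-benzo[d][1,3,2]dioxasilin-4-yl]acetic acid | OC(=O)C[C@]1(C(C)C)O[Si](C(C)(C)C)(C(C)(C)C)Oc2cc(C)ccc12 | intermediate
10 | N-ethyl-N-nitrosourea | CCN(N=O)C(N)=O | starting material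
11 | 2-[(4R)-2,2-di-tert-butyl-4-isopropyl-7-methyl-4H-benzo[d][1,3,2]dioxasilin-4-yl]acetyl chloride | ClC(=O)C[C@]1(C(C)C)O[Si](C(C)(C)C)(C(C)(C)C)Oc2cc(C)ccc12 | intermediate (not isolated)
12 | diazoethane | CC=[N+]=[N-] | intermediate (not isolated, used as ethereal solution)
13 | 3-diazo-1-[(4R)-2,2-di-tert-butyl-4-isopropyl-7-methyl-4H-benzo[d][1,3,2]dioxasilin-4-yl]butan-2-one | CC(=[N+]=[N-])C(=O)C[C@]1(C(C)C)O[Si](C(C)(C)C)(C(C)(C)C)Oc2cc(C)ccc12 | intermediate
14 | norcaradiene valence isomer of 15 (cyclopropane C1–C5–C10 fused to the cyclopentanone and to the 4-methylcyclohexa-2,4-diene ring that carries the silylene oxygen on C6) | CC1=C[C@@H]2[C@@]3(C)C(=O)C[C@]4(C(C)C)O[Si](C(C)(C)C)(C(C)(C)C)OC(=C1)[C@]234 | intermediate (not isolated)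
15 | (3R,8aR)-3,4-[(di-tert-butylsilanediyl)bis(oxy)]-3-isopropyl-6,8a-dimethyl-3,8a-dihydroazulen-1(2H)-one | CC=1C=C[C@@]2(C)C(=O)C[C@]3(C(C)C)O[Si](C(C)(C)C)(C(C)(C)C)OC(C=1)=C23 | intermediate
16 | (3R,8aR)-3,4-[(di-tert-butylsilanediyl)bis(oxy)]-3-isopropyl-6,8a-dimethyl-1,2,3,8a-tetrahydroazulen-1-ol (either epimer at C2) | CC=1C=C[C@@]2(C)C(O)C[C@]3(C(C)C)O[Si](C(C)(C)C)(C(C)(C)C)OC(C=1)=C23 | intermediate
17 | (3R,8aR)-3-isopropyl-6,8a-dimethyl-1,2,3,8a-tetrahydroazulene-1,3,4-triol (trienol) | CC=1C=C[C@@]2(C)C(O)C[C@@](O)(C(C)C)C2=C(O)C=1 | intermediate (not isolated)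
18 | (3R,3aR,8aR)-1,3-dihydroxy-3-isopropyl-6,8a-dimethyl-1,2,3,3a-tetrahydroazulen-4(8aH)-one (either epimer at C2) | CC=1C=C[C@@]2(C)C(O)C[C@@](O)(C(C)C)[C@@H]2C(=O)C=1 | intermediate
19 | (3R,3aR,8aR)-1,3-dihydroxy-3-isopropyl-6,8a-dimethyl-1,2,3,3a,8,8a-hexahydroazulen-4(5H)-one (either epimer at C2) | CC1=CC[C@@]2(C)C(O)C[C@@](O)(C(C)C)[C@@H]2C(=O)C1 | intermediate
20 | O-[(3R,3aR,8aR)-3-hydroxy-3-isopropyl-6,8a-dimethyl-4-oxo-1,2,3,3a,4,5,8,8a-octahydroazulen-1-yl] O-phenyl carbonothioate | CC1=CC[C@@]2(C)C(OC(=S)Oc3ccccc3)C[C@@](O)(C(C)C)[C@@H]2C(=O)C1 | intermediate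
21 | (3R,3aR,8aR)-3-hydroxy-3-isopropyl-6,8a-dimethyl-1,2,3,3a,8,8a-hexahydroazulen-4(5H)-one | CC1=CC[C@@]2(C)CC[C@@](O)(C(C)C)[C@@H]2C(=O)C1 | intermediate
22 | (3R,3aS,4S,8aR)-3-isopropyl-6,8a-dimethyl-1,2,3,3a,4,5,8,8a-octahydroazulene-3,4-diol | CC1=CC[C@@]2(C)CC[C@@](O)(C(C)C)[C@@H]2[C@@H](O)C1 | intermediate
23 | (E)-4-acetoxycinnamic acid | CC(=O)Oc1ccc(/C=C/C(=O)O)cc1 | starting material
24 | (3R,3aS,4S,8aR)-3-hydroxy-3-isopropyl-6,8a-dimethyl-1,2,3,3a,4,5,8,8a-octahydroazulen-4-yl (E)-3-(4-acetoxyphenyl)acrylate | CC1=CC[C@@]2(C)CC[C@@](O)(C(C)C)[C@@H]2[C@@H](OC(=O)/C=C/c2ccc(OC(C)=O)cc2)C1 | intermediate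
25 | (3R,3aS,4S,8aR)-3-hydroxy-3-isopropyl-6,8a-dimethyl-1,2,3,3a,4,5,8,8a-octahydroazulen-4-yl (E)-3-(4-hydroxyphenyl)acrylate | CC1=CC[C@@]2(C)CC[C@@](O)(C(C)C)[C@@H]2[C@@H](OC(=O)/C=C/c2ccc(O)cc2)C1 | target

Total step count: 15
Longest linear sequence: 15 steps (1 to 25); compounds 5, 10 and 23 are bought.

Steps most likely to fail

Step 7 (carbene addition). The carbenoid may be consumed before it reaches the arene, by 1,2-hydride migration from its own methyl group to a vinyl ketone or by insertion into the isopropyl methine C–H. Fallback: bring in the angular methyl after the ring expansion. It sets out from acid 9 by way of acid chloride 11. Trimethylsilyldiazomethane (THF/MeCN, 0 °C) should give the terminal diazoketone 1-diazo-3-[(4R)-2,2-di-tert-butyl-4-isopropyl-7-methyl-4H-benzo[d][1,3,2]dioxasilin-4-yl]propan-2-one F1, whose carbenoid has no hydrogen to migrate and belongs to the best-behaved substrate class for the arene addition. Rh2(OAc)4 in CH2Cl2 should then give the azulenone without the angular methyl, (3R,8aR)-3,4-[(di-tert-butylsilanediyl)bis(oxy)]-3-isopropyl-6-methyl-3,8a-dihydroazulen-1(2H)-one F2. Its doubly allylic C1–H is removed with KHMDS (THF, −78 °C), and the extended enolate is methylated with MeI at its α-carbon from the face opposite the isopropyl group (deconjugative α-alkylation). This comes back to the route at 15.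

Step 9 (unmasking). The free tertiary β-hydroxy dienone may dehydrate to the cross-conjugated trienone or open by retro-aldol cleavage, and C5 may be protonated to the cis ring fusion without equilibrating. Fallback: unmask the two oxygens in separate stages. It sets out from 16. One equivalent of Bu4NF buffered with AcOH (THF, −40 °C) should cleave only the enol Si–O bond and leave the tertiary oxygen as a fluorosilyl ether, (3R,3aR,8aR)-3-{[di-tert-butyl(fluoro)silyl]oxy}-1-hydroxy-3-isopropyl-6,8a-dimethyl-1,2,3,3a-tetrahydroazulen-4(8aH)-one F3. In F3, C5 can be equilibrated with a trace of amine base without retro-aldol risk. The hydrogenation of step 10 then gives (3R,3aR,8aR)-3-{[di-tert-butyl(fluoro)silyl]oxy}-1-hydroxy-3-isopropyl-6,8a-dimethyl-1,2,3,3a,8,8a-hexahydroazulen-4(5H)-one F4. Thioacylation as in step 11 gives O-[(3R,3aR,8aR)-3-{[di-tert-butyl(fluoro)silyl]oxy}-3-isopropyl-6,8a-dimethyl-4-oxo-1,2,3,3a,4,5,8,8a-octahydroazulen-1-yl] O-phenyl carbonothioate F5. Stannane reduction as in step 12 gives (3R,3aR,8aR)-3-{[di-tert-butyl(fluoro)silyl]oxy}-3-isopropyl-6,8a-dimethyl-1,2,3,3a,8,8a-hexahydroazulen-4(5H)-one F6. HF·pyridine then removes the fluorosilyl group, and the sequence comes back to the route at 21.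

Step 10 (1,4-hydrogenation). The hindered diene (C10 beside the quaternary C1, methyl on C8) may bind the chromium fragment poorly, or hydrogen may be delivered across the enone part instead. Fallback: dissolving-metal reduction with kinetic protonation. It sets out from 18. Li in NH3/THF at −78 °C transfers two electrons to the dienone, and protonation at the δ-carbon C10 leaves the trilithium dienolate of 19 (O–C6=C7–C8=C9, both hydroxyl groups as lithium alkoxides) F7. A rapid quench with solid NH4Cl protonates it at the α-carbon C7, which gives the β,γ-unsaturated ketone and comes back to the route at 19.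

Further compounds
F1 | step 7 | 1-diazo-3-[(4R)-2,2-di-tert-butyl-4-isopropyl-7-methyl-4H-benzo[d][1,3,2]dioxasilin-4-yl]propan-2-one | [N-]=[N+]=CC(=O)C[C@]1(C(C)C)O[Si](C(C)(C)C)(C(C)(C)C)Oc2cc(C)ccc12
F2 | step 7 | (3R,8aR)-3,4-[(di-tert-butylsilanediyl)bis(oxy)]-3-isopropyl-6-methyl-3,8a-dihydroazulen-1(2H)-one | CC=1C=C[C@H]2C(=O)C[C@]3(C(C)C)O[Si](C(C)(C)C)(C(C)(C)C)OC(C=1)=C23
F3 | step 9 | (3R,3aR,8aR)-3-{[di-tert-butyl(fluoro)silyl]oxy}-1-hydroxy-3-isopropyl-6,8a-dimethyl-1,2,3,3a-tetrahydroazulen-4(8aH)-one | CC=1C=C[C@@]2(C)C(O)C[C@@](O[Si](F)(C(C)(C)C)C(C)(C)C)(C(C)C)[C@@H]2C(=O)C=1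
F4 | step 9 | (3R,3aR,8aR)-3-{[di-tert-butyl(fluoro)silyl]oxy}-1-hydroxy-3-isopropyl-6,8a-dimethyl-1,2,3,3a,8,8a-hexahydroazulen-4(5H)-one | CC1=CC[C@@]2(C)C(O)C[C@@](O[Si](F)(C(C)(C)C)C(C)(C)C)(C(C)C)[C@@H]2C(=O)C1
F5 | step 9 | O-[(3R,3aR,8aR)-3-{[di-tert-butyl(fluoro)silyl]oxy}-3-isopropyl-6,8a-dimethyl-4-oxo-1,2,3,3a,4,5,8,8a-octahydroazulen-1-yl] O-phenyl carbonothioate | CC1=CC[C@@]2(C)C(OC(=S)Oc3ccccc3)C[C@@](O[Si](F)(C(C)(C)C)C(C)(C)C)(C(C)C)[C@@H]2C(=O)C1
F6 | step 9 | (3R,3aR,8aR)-3-{[di-tert-butyl(fluoro)silyl]oxy}-3-isopropyl-6,8a-dimethyl-1,2,3,3a,8,8a-hexahydroazulen-4(5H)-one | CC1=CC[C@@]2(C)CC[C@@](O[Si](F)(C(C)(C)C)C(C)(C)C)(C(C)C)[C@@H]2C(=O)C1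
F7 | step 10 | trilithium dienolate of 19 (3-isopropyl-6,8a-dimethyl-1,2,3,3a,8,8a-hexahydroazulene-1,3,4-triolate) | [Li+].[Li+].[Li+].CC1=CC[C@@]2(C)C([O-])C[C@@]([O-])(C(C)C)[C@@H]2C([O-])=C1
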